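**Strategy.** The plan cuts ring A at C8a–C8, C7–C6 and C4a–C8a. Ring A bears oxygen at C8a (O1) and C7, prenyl groups at C8 and C6 and hydrogen at C5, a 1,3-dioxygenated pattern that maps onto a vinylketene plus a siloxyalkyne. Photolysis of 4-diazo-7-methylocta-1,6-dien-3-one with triisopropyl(5-methylhex-4-en-1-ynyloxy)silane, then warming, should assemble the whole arene in one operation, with O1 free and O7 silylated and both prenyl groups already in place. Ring C is then grown from the free phenol through a chromone, and C2 is set by rhodium-catalysed asymmetric addition of the arylboronic acid.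

Key step: step 5

Assumption: ring atoms carry flavanone numbers throughout. The (S,S) antipode of the diene ligand in step 10 is chosen by analogy with the facial sense this ligand class shows with cyclic enones. The (R,R) antipode would be taken instead if a trial addition showed the opposite sense.

Precursor design: the triisopropylsilyl group is kept because it makes the ynol silyl ether isolable and should survive steps 6–10. The diazo ketone is made last, kept cold and dark, and irradiated at once in dilute solution with the ynol ether in excess, so that the vinylketene is trapped as it forms.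

**Step 1**
Reactants: 1 5-bromo-2-methylpent-2-ene; 2 acrolein
Product: 4 7-methylocta-1,6-dien-3-ol (racemic), via 4-methylpent-3-enylmagnesium bromide 3 (not isolated)
Conditions: Mg, THF, rt; then 2, −78 °C → 0 °C; aq. NH4Cl
Reagents that add atoms: none
Why: Grignard formation from the primary bromide and 1,2-addition of the hard organomagnesium reagent to the aldehyde carbon of acrolein at low temperature; the carbinol centre forms racemic and is erased in step 2.

**Step 2**
Reactants: 4 7-methylocta-1,6-dien-3-ol
Product: 5 7-methylocta-1,6-dien-3-one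
Conditions: Dess–Martin periodinane, CH2Cl2, 0 °C → rt
Reagents that add atoms: none
Why: Dess–Martin oxidation of the secondary allylic alcohol under neutral, anhydrous conditions should give the vinyl ketone without touching the trisubstituted alkene; the enone is used promptly.

**Step 3**
Reactants: 5 7-methylocta-1,6-dien-3-one
Product: 8 4-diazo-7-methylocta-1,6-dien-3-one, via lithium dienolate 6 (not isolated), via trifluoroacetyl diketone 7 (not isolated)
Conditions: LiN(SiMe3)2 (1.1 equiv), THF, −78 °C, 5 added slowly; CF3CO2CH2CF3, −78 °C; aq. HCl, crude 7 carried on; MsN3, Et3N, H2O (1 equiv), MeCN, rt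
Reagents that add atoms: methanesulfonyl azide, CS(=O)(=O)N=[N+]=[N-]
Why: Detrifluoroacetylative diazo transfer (Danheiser diazo transfer): only C4 can be deprotonated because the vinyl side has no enolisable hydrogen, the trifluoroacetyl group activates C4 towards the sulfonyl azide, and cleavage of that group as the N-sulfonyl amide leaves the diazo ketone.

**Step 4**
Reactants: 9 ethyl 4-methylpent-3-enoate
Product: 12 triisopropyl(5-methylhex-4-en-1-ynyloxy)silane, via dibromoketone lithium enolate 10 (not isolated), via lithium ynolate 11 (not isolated)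
Conditions: CH2Br2, lithium 2,2,6,6-tetramethylpiperidide (from the amine and n-BuLi), THF, −78 °C; 9; LiN(SiMe3)2, −78 → −20 °C; n-BuLi, −78 °C → rt; i-Pr3SiCl, −78 °C → rt
Reagents that add atoms: dibromomethane, BrCBr; chlorotriisopropylsilane, CC(C)[Si](Cl)(C(C)C)C(C)C
Why: Kowalski ester homologation: dibromomethyllithium adds to the ester, the derived dibromo enolate undergoes bromine–lithium exchange and a carbenoid 1,2-shift of the prenyl group to give the ynolate, which the bulky silyl chloride traps on oxygen.

**Step 5**
Reactants: 8 4-diazo-7-methylocta-1,6-dien-3-one; 12 triisopropyl(5-methylhex-4-en-1-ynyloxy)silane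
Product: 17 2,4-bis(3-methylbut-2-enyl)-3-(triisopropylsilyloxy)phenol, via vinylketene 13 (not isolated), via vinylcyclobutenone 14 (not isolated), via dienylketene 15 (not isolated), via cyclohexadienone 16 (not isolated)
Conditions: 12 (1.5 equiv), hν (254 nm, low-pressure Hg lamps, Vycor), degassed ClCH2CH2Cl, rt; then 80 °C
Reagents that add atoms: none
Why: Light expels N2 from 8 and the vinyl group shifts from the carbonyl carbon (future C8a) to the former diazo carbon (future C6) in a Wolff rearrangement, which gives vinylketene 13 and also sets the C5–C6 bond. The ketene carbon is then attacked by the electron-rich, prenyl-bearing carbon of 12 in a [2+2] cycloaddition that forms C8a–C8 and C7–C6 and gives the 3-silyloxy-4-vinylcyclobut-2-enone 14, a four-membered ring that is only transient. Four-electron electrocyclic opening of 14 (cleaving the old C8a–C6 bond) gives dienylketene 15, and ring A closes by a thermal six-electron disrotatory electrocyclisation that forms C4a–C8a, after which dienone 16 tautomerises to the phenol. The closest known reaction type is the Danheiser benzannulation of photochemically generated vinylketenes with siloxyalkynes to give resorcinol monosilyl ethers. No stereocentre is formed. The step needs one regiochemical outcome in the [2+2] event, secured by the polarisation of the ynol silyl ether (its carbon remote from oxygen is the nucleophile, the ketene carbonyl carbon the electrophile), and it needs the Wolff shift to outrun a 1,2-hydrogen shift from the allylic CH2, which the good migrating ability of the vinyl group and trapping by excess 12 should favour.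

**Step 6**
Reactants: 17 2,4-bis(3-methylbut-2-enyl)-3-(triisopropylsilyloxy)phenol
Product: 19 2-hydroxy-3,5-bis(3-methylbut-2-enyl)-4-(triisopropylsilyloxy)benzaldehyde, via hydroxymethylphenol 18 (not isolated)
Conditions: MgCl2, Et3N, (CH2O)n, MeCN, reflux; aq. citric acid
Reagents that add atoms: paraformaldehyde, reacting as formaldehyde, C=O
Why: Magnesium-mediated ortho-formylation (Casnati–Skattebøl): the magnesium phenoxide delivers formaldehyde to C4a, the only free position ortho to O1 (C8 and the para position C6 are blocked), and the benzylic alkoxide is oxidised in the flask by hydride transfer to a second formaldehyde.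

**Step 7**
Reactants: 19 2-hydroxy-3,5-bis(3-methylbut-2-enyl)-4-(triisopropylsilyloxy)benzaldehyde
Product: 20 6-(1-hydroxyethyl)-2,4-bis(3-methylbut-2-enyl)-3-(triisopropylsilyloxy)phenol (racemic)
Conditions: MeMgBr (3 equiv), THF, −78 °C → 0 °C; aq. NH4Cl
Reagents that add atoms: methylmagnesium bromide, C[Mg]Br
Why: Grignard addition to the aldehyde after the first equivalent has deprotonated the phenol; the carbinol centre is racemic and is removed in step 8.

**Step 8**
Reactants: 20 6-(1-hydroxyethyl)-2,4-bis(3-methylbut-2-enyl)-3-(triisopropylsilyloxy)phenol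
Product: 21 1-[2-hydroxy-3,5-bis(3-methylbut-2-enyl)-4-(triisopropylsilyloxy)phenyl]ethanone
Conditions: activated MnO2, CH2Cl2, rt
Reagents that add atoms: none
Why: MnO2 oxidation of a benzylic alcohol under neutral conditions; every ortho and para position of the phenol is substituted, so oxidative coupling has no site.

**Step 9**
Reactants: 21 1-[2-hydroxy-3,5-bis(3-methylbut-2-enyl)-4-(triisopropylsilyloxy)phenyl]ethanone
Product: 23 6,8-bis(3-methylbut-2-enyl)-7-(triisopropylsilyloxy)-4H-chromen-4-one, via enaminone 22 (not isolated)
Conditions: Me2NCH(OMe)2, PhMe, 90 °C; evaporate; AcOH, PhMe, 60 °C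
Reagents that add atoms: N,N-dimethylformamide dimethyl acetal, COC(OC)N(C)C
Why: Condensation of the methyl ketone with the amide acetal gives the enaminone, and acid-promoted addition of O1 to C2 with loss of dimethylamine closes ring C (enaminone-to-chromone cyclisation); acetic acid is too weak to cyclise the C8 prenyl onto O1 or to cleave the silyl ether.

**Step 10**
Reactants: 23 6,8-bis(3-methylbut-2-enyl)-7-(triisopropylsilyloxy)-4H-chromen-4-one; 24 4-methoxyphenylboronic acid
Product: 25 (2S)-2-(4-methoxyphenyl)-6,8-bis(3-methylbut-2-enyl)-7-(triisopropylsilyloxy)chroman-4-one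
Conditions: 24 (2.5 equiv), [RhCl(C2H4)2]2 (2.5 mol %), (S,S)-2,5-diphenylbicyclo[2.2.2]octa-2,5-diene (5.5 mol %), KOH (20 mol %), dioxane/H2O (10:1), 40 °C
Reagents that add atoms: none
Why: Rhodium-catalysed asymmetric 1,4-addition (Hayashi–Miyaura reaction) of an arylboronic acid to a chromone: the aryl–rhodium–diene complex inserts the C2=C3 bond on the face dictated by the twofold-symmetric chiral diene and protonation of the oxa-allyl rhodium species releases the flavanone, so the ligand alone sets C2 as S.

**Step 11**
Reactants: 25 (2S)-2-(4-methoxyphenyl)-6,8-bis(3-methylbut-2-enyl)-7-(triisopropylsilyloxy)chroman-4-one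
Product: 26 (2S)-7-hydroxy-2-(4-methoxyphenyl)-6,8-bis(3-methylbut-2-enyl)chroman-4-one (the target flavanone)
Conditions: Bu4NF, AcOH (1:1), THF, 0 °C
Reagents that add atoms: none
Why: Fluoride-induced cleavage of the aryl silyl ether; the acetic acid buffer protonates the phenoxide at once and keeps the medium non-basic, so the flavanone should not open by retro-oxa-Michael reaction and C2 should keep its configuration.

**Compound list**
1 | 5-bromo-2-methylpent-2-ene | CC(C)=CCCBr | starting material
2 | acrolein | C=CC=O | starting material
3 | 4-methylpent-3-enylmagnesium bromide | CC(C)=CCC[Mg]Br | intermediate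
4 | 7-methylocta-1,6-dien-3-ol (racemic) | C=CC(O)CCC=C(C)C | intermediate
5 | 7-methylocta-1,6-dien-3-one | C=CC(=O)CCC=C(C)C | intermediate
6 | lithium 7-methylocta-1,3,6-trien-3-olate (enolate geometry of no consequence) | [Li+].[O-]C(C=C)=CCC=C(C)C | intermediate
7 | 1,1,1-trifluoro-3-(3-methylbut-2-enyl)hex-5-ene-2,4-dione (racemic, largely enolised) | C=CC(=O)C(CC=C(C)C)C(=O)C(F)(F)F | intermediate
8 | 4-diazo-7-methylocta-1,6-dien-3-one | C=CC(=O)C(=[N+]=[N-])CC=C(C)C | intermediate
9 | ethyl 4-methylpent-3-enoate | CCOC(=O)CC=C(C)C | starting material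
10 | lithium 1,1-dibromo-5-methylhexa-1,4-dien-2-olate | [Li+].[O-]C(CC=C(C)C)=C(Br)Br | intermediate
11 | lithium 5-methylhex-4-en-1-yn-1-olate | [Li+].[O-]C#CCC=C(C)C | intermediate
12 | triisopropyl(5-methylhex-4-en-1-ynyloxy)silane | CC(C)=CCC#CO[Si](C(C)C)(C(C)C)C(C)C | intermediate
13 | 2-ethenyl-5-methylhexa-1,4-dien-1-one | C=CC(=C=O)CC=C(C)C | intermediate
14 | 4-ethenyl-2,4-bis(3-methylbut-2-enyl)-3-(triisopropylsilyloxy)cyclobut-2-en-1-one (racemic) | C=CC1(CC=C(C)C)C(=O)C(CC=C(C)C)=C1O[Si](C(C)C)(C(C)C)C(C)C | intermediate
15 | (3E)-2,4-bis(3-methylbut-2-enyl)-3-(triisopropylsilyloxy)hexa-1,3,5-trien-1-one | O=C=C(CC=C(C)C)/C(O[Si](C(C)C)(C(C)C)C(C)C)=C(/CC=C(C)C)C=C | intermediate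
16 | 2,4-bis(3-methylbut-2-enyl)-3-(triisopropylsilyloxy)cyclohexa-2,4-dien-1-one | O=C1CC=C(CC=C(C)C)C(O[Si](C(C)C)(C(C)C)C(C)C)=C1CC=C(C)C | intermediate
17 | 2,4-bis(3-methylbut-2-enyl)-3-(triisopropylsilyloxy)phenol | Oc1ccc(CC=C(C)C)c(O[Si](C(C)C)(C(C)C)C(C)C)c1CC=C(C)C | intermediate
18 | 6-(hydroxymethyl)-2,4-bis(3-methylbut-2-enyl)-3-(triisopropylsilyloxy)phenol | OCc1cc(CC=C(C)C)c(O[Si](C(C)C)(C(C)C)C(C)C)c(CC=C(C)C)c1O | intermediate
19 | 2-hydroxy-3,5-bis(3-methylbut-2-enyl)-4-(triisopropylsilyloxy)benzaldehyde | O=Cc1cc(CC=C(C)C)c(O[Si](C(C)C)(C(C)C)C(C)C)c(CC=C(C)C)c1O | intermediate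
20 | 6-(1-hydroxyethyl)-2,4-bis(3-methylbut-2-enyl)-3-(triisopropylsilyloxy)phenol (racemic) | CC(O)c1cc(CC=C(C)C)c(O[Si](C(C)C)(C(C)C)C(C)C)c(CC=C(C)C)c1O | intermediate
21 | 1-[2-hydroxy-3,5-bis(3-methylbut-2-enyl)-4-(triisopropylsilyloxy)phenyl]ethanone | CC(=O)c1cc(CC=C(C)C)c(O[Si](C(C)C)(C(C)C)C(C)C)c(CC=C(C)C)c1O | intermediate
22 | (E)-3-(dimethylamino)-1-[2-hydroxy-3,5-bis(3-methylbut-2-enyl)-4-(triisopropylsilyloxy)phenyl]prop-2-en-1-one | CN(C)/C=C/C(=O)c1cc(CC=C(C)C)c(O[Si](C(C)C)(C(C)C)C(C)C)c(CC=C(C)C)c1O | intermediate
23 | 6,8-bis(3-methylbut-2-enyl)-7-(triisopropylsilyloxy)-4H-chromen-4-one | O=c1ccoc2c(CC=C(C)C)c(O[Si](C(C)C)(C(C)C)C(C)C)c(CC=C(C)C)cc12 | intermediate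
24 | 4-methoxyphenylboronic acid | COc1ccc(B(O)O)cc1 | starting material
25 | (2S)-2-(4-methoxyphenyl)-6,8-bis(3-methylbut-2-enyl)-7-(triisopropylsilyloxy)chroman-4-one | COc1ccc([C@@H]2CC(=O)c3cc(CC=C(C)C)c(O[Si](C(C)C)(C(C)C)C(C)C)c(CC=C(C)C)c3O2)cc1 | intermediate
26 | (2S)-7-hydroxy-2-(4-methoxyphenyl)-6,8-bis(3-methylbut-2-enyl)chroman-4-one (the target flavanone) | COc1ccc([C@@H]2CC(=O)c3cc(CC=C(C)C)c(O)c(CC=C(C)C)c3O2)cc1 | target

**Step count**
Total: 11 steps. Longest linear sequence: 10 steps (steps 1, 2, 3, 5, 6, 7, 8, 9, 10, 11).

**Steps most likely to fail**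

1. Step 5. The carbene-like excited state may undergo a 1,2-hydrogen shift from the allylic CH2 instead of the Wolff shift. The vinyl diazo ketone or the prenylated intermediates may degrade under the lamp, and the product phenol may be acylated by vinylketene that has not been trapped. The fallback generates the same vinylketene thermally in the dark, with no carbene involved. Commercial (E)-but-2-enoic acid is converted with LiN(i-Pr)2 (2 equiv, THF, −78 → 0 °C) into its dienediolate and alkylated at the α-carbon with 1-bromo-3-methylbut-2-ene to give 2-ethenyl-5-methylhex-4-enoic acid F1. Oxalyl chloride with catalytic DMF in CH2Cl2 should then give 2-ethenyl-5-methylhex-4-enoyl chloride F2. Slow addition of Et3N to F2 and siloxyalkyne 12 in toluene at rt, followed by heating to 80 °C, removes HCl across the α-carbon and the carbonyl group. The fallback sets out from siloxyalkyne 12 (diazo ketone 8 is not used) and comes back to the route at vinylketene 13, which goes on to phenol 17 as in step 5.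

2. Step 3. While enone and lithium enolate coexist during deprotonation, the enolate or the amide base may add to the vinyl ketone in Michael fashion and start oligomerisation, so that little enolate reaches the trifluoroacetate. The fallback separates enolisation from the strong base. Enone 5 is silylated under soft conditions (Me3SiOTf, Et3N, CH2Cl2, 0 °C) to give trimethyl{[(3Z)-7-methylocta-1,3,6-trien-3-yl]oxy}silane F3, which is distilled. Cleavage of F3 with MeLi (THF, 0 °C) gives the amine-free lithium dienolate at a point where no enone is left in the flask. The fallback sets out from enone 5 and comes back to the route at lithium dienolate 6, which is trifluoroacetylated and carried through the diazo transfer as in step 3.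

3. Step 4. Dibromomethyllithium or the amide base may remove a proton from the doubly activated CH2 of the β,γ-unsaturated ester instead of adding to the carbonyl group, which returns the ester or its conjugated isomer. The fallback reaches the ynolate by oxidation of a lithium acetylide and not by ester homologation. Commercial 1-bromo-3-methylbut-2-ene is coupled with ethynylmagnesium bromide (CuCl cat., THF) to give 5-methylhex-4-en-1-yne F4. LiN(SiMe3)2 (THF, −78 °C) gives (5-methylhex-4-en-1-ynyl)lithium F5, and lithium tert-butyl peroxide (t-BuOOLi, from anhydrous t-BuOOH and LiN(SiMe3)2, THF, −78 → 0 °C) transfers oxygen to the acetylide carbon. The fallback consumes no numbered compound: it replaces ester 9 by the two commercial reagents and comes back to the route at lithium ynolate 11, which is silylated to 12 as in step 4.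

**Further compounds**
F1 | step 5 | 2-ethenyl-5-methylhex-4-enoic acid (racemic) | C=CC(CC=C(C)C)C(=O)O
F2 | step 5 | 2-ethenyl-5-methylhex-4-enoyl chloride (racemic) | C=CC(CC=C(C)C)C(=O)Cl
F3 | step 3 | trimethyl{[(3Z)-7-methylocta-1,3,6-trien-3-yl]oxy}silane | C=C/C(O[Si](C)(C)C)=C/CC=C(C)C
F4 | step 4 | 5-methylhex-4-en-1-yne | C#CCC=C(C)C
F5 | step 4 | (5-methylhex-4-en-1-ynyl)lithium | [Li]C#CCC=C(C)C
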